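# Proposed total synthesis of lychnophorolide B by O→C acyl-transfer ring expansion of a seven-membered lactone

## Structural features

Germacrane numbering is used. The target is a ten-membered carbocycle C1–C10 in which O10 bridges C10 and C3. C10–C1(=O)–C2=C3–O10 is therefore a 3(2H)-furanone, and the core is an 11-oxabicyclo[6.2.1]undecane. Five contiguous sp2 carbons (C1–C5) lie in the carbocycle: C2=C3 is E with respect to the large ring, C4=C5 is Z (C3 and C6 cis), and C4 carries the free allylic C15H2OH. An α-methylene-γ-butyrolactone (O6–C12(=O)–C11(=C13H2)–C7) is trans-fused at C6–C7, and C8 carries an (E)-2-methylbut-2-enoate (tiglate). C6 (R), C7 (R) and C8 (S) are contiguous and all-syn along the chain C5–C9 (O6, C11 and O8 on one side). The quaternary C10 (R; C14H3 and O10) is insulated by C9H2 and is 1,3-syn to O8. The fragile groups are the two Michael acceptors (C13 and the cross-conjugated dienone), the free C15 hydroxyl, and the O8 ester, which can migrate to O6 or allow 6,12→8,12 relactonisation. The real difficulty is the strained, bridged ten-membered ring, which resists end-to-end closure, together with the Z-C4=C5 bond inside it. The key step exploits two facts. The furanone is a dehydrated C1/C3 diketone bearing O10. O8 sits on a carbon only three atoms (C9, C10, C1) from the nucleophilic C2, so C3 can first be parked on O8 as the seven-membered lactone ring O8–C3–C4=C5–C6–C7–C8 and then be handed from O8 to C2.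

## Logic of the disconnections

**O6–C12 (33 ⇒ 32 ⇒ 29).** The lactone C–O bond is cut, C12 is lowered to the alcohol level, and O15 is masked in 32. The α-methylene lactone is the most electrophilic unit. Its C12 carbonyl and C13 terminus would compete for every alkoxide and enolate formed earlier. Removing it leaves an inert 2-methylene-1,4-diol. The forward oxidation must pick the primary allylic O12–H, so O15 has to stay masked until the last step.

**O8–acyl (29 ⇒ 28 ⇒ 26 + 27).** The tiglate C–O bond is cut because O8 is needed earlier as the carrier of C3. O8 appears in 26 as the only free hydroxyl, so no differentiation is required. The demand is acylation of a hindered secondary alcohol, and later desilylation under conditions that do not move the ester to O6.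

**Key disconnection: C2–C3 and C3–O10 cut, C3–O8 reconnected (26 ⇒ 23).** In one sentence, this is an O→C acyl-transfer ring expansion of the seven-membered lactone 23.
- The bridged ten-membered ring is traded for a monocyclic lactone with a side chain.
- The C2–C3 bond then forms through a seven-membered transition state instead of a ten-membered one.
- The Z geometry at C4=C5 comes from the small ring.
- O8 is set free exactly where the ester must go.
- The demand is that C2 be the only enolisable ketone position and C3 the only acyl electrophile.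

**C4=C5 (23 ⇒ 22).** The trisubstituted alkene is cut by retro-metathesis inside the seven-membered ring, where only the Z isomer can exist. The gain is an acyclic triene ester. The demand is closure onto a 1,1-disubstituted acrylate next to an allylic silyl ether.

**C1=O and O8–C3 (22 ⇒ 21 ⇒ 16 + 19).** The methyl ketone is traced to a terminal alkyne. The alkyne survives Grignard and hydride reagents and cannot lactonise with O8. The ester bond is cut to give the alcohol and the C3–C4–C15 acid. The demand is a free O8–H beside protected O6 and O12.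

**O–Si and C12–O (16 ⇒ 15 ⇒ 14).** The two silyl ethers and then the C12–O bond are removed. C12 oxygen is put on an isopropenyl group by allylic C–H oxidation. The demand is discrimination of O6–H and O12–H from the more hindered O8–H, and of the 1,1-disubstituted alkene from the vinyl group.

**C6–H and C5–C6 (14 ⇒ 12 ⇒ 11 ⇒ 10).** The carbinol hydrogen and the vinyl–carbonyl bond are cut. C6 is then set from C8 by a chelate-controlled 1,3-syn reduction. The demand is gentle handling of the β-hydroxy vinyl ketone 12.

**C7–C8 (10 ⇒ 8 + 5).** The aldol bond between the two halves is cut. C7 and C8 are set together by the auxiliary, independently of C10. The demand is α-selective reaction of a dienolate.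

**C10–O and C9–H (5 ⇒ 4 ⇒ 3 ⇒ 2 ⇒ 1).** The six carbons C8–C9–C10(C14)–C1–C2 map onto the commercial enynol 1. The quaternary C10–O bond comes from an asymmetric epoxidation and C9–H from a regioselective reductive opening.

**Small pieces (19 ⇒ 17 + 18; 8 ⇒ 6 + 7).** The C15–O ether bond and the N–acyl bond are cut to commercial materials.

## Other disconnections considered

Alternative 1: This is the cut that comes to mind first. C6–C7 is cut together with O6–C12. The forward step is an intramolecular Barbier or Nozaki–Hiyama–Kishi allylation of the (Z)-enal in the seco bromide A1, followed by lactonisation, with the furanone made beforehand from a hydroxy ynone.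
- It is an end-to-end closure of a ring that already contains the rigid furanone and the Z-alkene, so the full strain and transannular cost is paid in the C–C bond-forming transition state under high dilution.
- C6 and C7 would both be created in that step, with control only from the remote C8 and C10 centres.
- The isomerisable Z-enal and the dienone have to be carried as electrophiles through metal-mediated chemistry.
- The chosen plan sets C6–C8 by reagent and chelate control in open-chain compounds and never closes a ring larger than seven in one event.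

Alternative 2: C4=C5 is cut in the finished bicycle, with ring-closing metathesis of the triene A2 as the forward step.
- Metathesis is reversible, so a strained ten-membered product with a trisubstituted, electron-poor alkene should lose to oligomers or to no reaction.
- The Z geometry is not enforced in a ten-membered ring.
- The α-methylene lactone is a further olefin partner.
- The chosen plan makes the same alkene by the same reaction type inside a seven-membered ring, where ring size favours closure and dictates Z.

Alternative 3: C9–C10 is cut and O10 reconnected to C7. The forward step is metal-carbenoid formation from the diazoketone A3, oxonium ylide formation and [2,3]-shift, which enlarges the dihydropyran by three atoms.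
- The step is attractive because it creates the oxa-bridged ring and the C10 quaternary centre at once.
- However, an α-methyl carbenoid can collapse by 1,2-hydride shift.
- The product carries a C7=C8 alkene and an sp3 C3.
- C8–O, C7–H, the whole C11–C13 unit and the C2=C3 unsaturation would then have to be added on the strained ring, with stereocontrol left to its conformation. This costs more steps than it saves.

Key step: step 16

Remark (assumption): the acyl group written OC(=O)/C(C)=C/C is read as the (E)-2-methylbut-2-enoate (tiglate), and commercial 1 is taken as the pure E isomer.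

## Route

Step 1
Reactants: 1 (E)-3-methylpent-2-en-4-yn-1-ol
Product: 2 [(2S,3S)-3-ethynyl-3-methyloxiran-2-yl]methanol
Conditions: Ti(OiPr)4 (cat.), L-(+)-DET (cat.), t-BuOOH, 4 Å MS, CH2Cl2, −20 °C
Reagents that add atoms: tert-butyl hydroperoxide, CC(C)(C)OO
Why: Sharpless asymmetric epoxidation of an (E)-trisubstituted allylic alcohol; L-(+)-tartrate delivers oxygen in the same facial sense as for other (E)-3-methylalk-2-en-1-ols and gives the (2S,3S)-epoxide, which fixes the future C10–O bond. The alkyne is inert to the titanium peroxide.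

Step 2
Reactants: 2 [(2S,3S)-3-ethynyl-3-methyloxiran-2-yl]methanol
Product: 3 (3R)-3-methylpent-4-yne-1,3-diol
Conditions: Red-Al, THF, −20 → 0 °C; Rochelle salt
Reagents that add atoms: none
Why: Hydroxyl-directed Red-Al opening of a 2,3-epoxy alcohol delivers hydride to the carbon next to the carbinol (future C9) and gives the 1,3-diol. The C–O bond at the quaternary carbon is not touched, so C10 keeps its geometry (the descriptor becomes R only through a priority change). Low temperature and a small excess of hydride keep hydroalumination of the propargylic alkoxide slow.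

Step 3
Reactants: 3 (3R)-3-methylpent-4-yne-1,3-diol
Product: 4 (3R)-3-methyl-1,3-bis(triethylsilyloxy)pent-4-yne
Conditions: TESOTf, 2,6-lutidine, CH2Cl2, −78 → 0 °C
Reagents that add atoms: triethylsilyl trifluoromethanesulfonate, CC[Si](CC)(CC)OS(=O)(=O)C(F)(F)F
Why: Exhaustive silylation; the triflate is needed for the hindered tertiary propargylic alcohol. No stereocentre is involved.

Step 4
Reactants: 4 (3R)-3-methyl-1,3-bis(triethylsilyloxy)pent-4-yne
Product: 5 (3R)-3-methyl-3-(triethylsilyloxy)pent-4-ynal
Conditions: (COCl)2, DMSO, CH2Cl2, −78 → −30 °C; Et3N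
Reagents that add atoms: none
Why: Swern oxidation converts a primary triethylsilyl ether directly into the aldehyde, while the tertiary silyl ether survives. The β-silyloxy aldehyde is made cold and used at once, which avoids β-elimination.

Step 5
Reactants: 6 (4R)-4-benzyl-1,3-oxazolidin-2-one; 7 3-methylbut-2-enoyl chloride
Product: 8 (4R)-4-benzyl-3-(3-methylbut-2-enoyl)-1,3-oxazolidin-2-one
Conditions: n-BuLi, THF, −78 °C; then 7, −78 → 0 °C
Reagents that add atoms: none
Why: Standard N-acylation of a lithiated oxazolidinone with an acid chloride.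

Step 6
Reactants: 8 (4R)-4-benzyl-3-(3-methylbut-2-enoyl)-1,3-oxazolidin-2-one; 5 (3R)-3-methyl-3-(triethylsilyloxy)pent-4-ynal
Product: 10 (4R)-4-benzyl-3-[(2R,3S,5R)-3-hydroxy-5-methyl-2-(prop-1-en-2-yl)-5-(triethylsilyloxy)hept-6-ynoyl]-1,3-oxazolidin-2-one, via boron dienolate 9 (not isolated)
Conditions: Bu2BOTf, Et3N, CH2Cl2, −78 → 0 °C; 5, −78 → 0 °C; pH 7 buffer, MeOH, H2O2
Reagents that add atoms: none
Why: Evans syn-aldol in its deconjugative form: soft enolisation removes a γ-hydrogen to give the Z-dienolate 9, which reacts at its α-carbon through a Zimmerman–Traxler chair. The (R)-auxiliary sets C7 (R) and C8 (S) by reagent control, and the remote C10 centre has little influence. Either γ-methyl group gives the same isopropenyl product.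

Step 7
Reactants: 10 (4R)-4-benzyl-3-[(2R,3S,5R)-3-hydroxy-5-methyl-2-(prop-1-en-2-yl)-5-(triethylsilyloxy)hept-6-ynoyl]-1,3-oxazolidin-2-one
Product: 11 (2R,3S,5R)-3-hydroxy-N-methoxy-N,5-dimethyl-2-(prop-1-en-2-yl)-5-(triethylsilyloxy)hept-6-ynamide
Conditions: MeNHOMe·HCl, AlMe3, CH2Cl2, −10 °C → rt; Rochelle salt
Reagents that add atoms: N,O-dimethylhydroxylamine hydrochloride, CNOC.Cl
Why: Aluminium amide transamination of an Evans aldol imide to the Weinreb amide, assisted by the free β-hydroxyl. The conditions are non-basic enough to leave the β,γ-alkene and C7 in place, and the auxiliary is recovered.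

Step 8
Reactants: 11 (2R,3S,5R)-3-hydroxy-N-methoxy-N,5-dimethyl-2-(prop-1-en-2-yl)-5-(triethylsilyloxy)hept-6-ynamide
Product: 12 (4R,5S,7R)-5-hydroxy-7-methyl-4-(prop-1-en-2-yl)-7-(triethylsilyloxy)non-1-en-8-yn-3-one
Conditions: CH2=CHMgBr (excess), THF, −78 → 0 °C; cold aq. NH4Cl
Reagents that add atoms: vinylmagnesium bromide, C=C[Mg]Br
Why: Weinreb ketone synthesis; the chelated tetrahedral adduct persists until the cold quench, so the vinyl ketone never meets the Grignard reagent. The excess reagent is consumed by O–H and C≡C–H, and the alkyne mask at C1 is otherwise inert.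

Step 9
Reactants: 12 (4R,5S,7R)-5-hydroxy-7-methyl-4-(prop-1-en-2-yl)-7-(triethylsilyloxy)non-1-en-8-yn-3-one
Product: 14 (3R,4R,5S,7R)-7-methyl-4-(prop-1-en-2-yl)-7-(triethylsilyloxy)non-1-en-8-yne-3,5-diol, via boron chelate 13 (not isolated)
Conditions: Et2BOMe, THF/MeOH 4:1, −78 °C; NaBH4; then H2O2, pH 7 buffer
Reagents that add atoms: none
Why: Narasaka–Prasad reduction: in the six-membered chelate 13 the C9 chain is equatorial and the C11 group axial. Hydride enters axially on the face opposite to C11 and gives the 1,3-syn diol, which sets C6 (R) and completes the all-syn triad. The chelated carbonyl is reduced 1,2 at −78 °C.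

Step 10
Reactants: 14 (3R,4R,5S,7R)-7-methyl-4-(prop-1-en-2-yl)-7-(triethylsilyloxy)non-1-en-8-yne-3,5-diol
Product: 15 (3R,4R,5S,7R)-4-(3-hydroxyprop-1-en-2-yl)-7-methyl-7-(triethylsilyloxy)non-1-en-8-yne-3,5-diol
Conditions: SeO2 (cat.), t-BuOOH, CH2Cl2, 0 °C → rt
Reagents that add atoms: tert-butyl hydroperoxide, CC(C)(C)OO (terminal source of the oxygen atom, passed on by catalytic selenium dioxide, O=[Se]=O)
Why: Selenium dioxide allylic hydroxylation (ene reaction, then [2,3]-shift), well known for isopropenyl groups next to free carbinols. The more nucleophilic 1,1-disubstituted alkene reacts before the vinyl group, and its CH3 before the tertiary C7–H, so only C12 is oxidised.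

Step 11
Reactants: 15 (3R,4R,5S,7R)-4-(3-hydroxyprop-1-en-2-yl)-7-methyl-7-(triethylsilyloxy)non-1-en-8-yne-3,5-diol
Product: 16 (3R,4R,5S,7R)-3-(tert-butyldimethylsilyloxy)-4-[3-(tert-butyldimethylsilyloxy)prop-1-en-2-yl]-7-methyl-7-(triethylsilyloxy)non-1-en-8-yn-5-ol
Conditions: TBSCl (2.1 equiv), imidazole, DMF, −10 → 0 °C
Reagents that add atoms: tert-butyldimethylsilyl chloride, CC(C)(C)[Si](C)(C)Cl
Why: Sterically governed silylation: the primary O12–H reacts first, then the allylic O6–H flanked by the small vinyl group. O8–H is shielded by the neighbouring CH2–C10(CH3)(OTES) unit and should remain free.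

Step 12
Reactants: 17 2-(bromomethyl)prop-2-enoic acid; 18 (4-methoxyphenyl)methanol
Product: 19 2-{[(4-methoxybenzyl)oxy]methyl}prop-2-enoic acid
Conditions: NaH (2.2 equiv), THF, 0 °C → rt; then 1 M HCl
Reagents that add atoms: none
Why: Williamson-type displacement of the allylic bromide of the carboxylate by the alkoxide. Direct and allylic (SN2′) attack give the same product.

Step 13
Reactants: 16 (3R,4R,5S,7R)-3-(tert-butyldimethylsilyloxy)-4-[3-(tert-butyldimethylsilyloxy)prop-1-en-2-yl]-7-methyl-7-(triethylsilyloxy)non-1-en-8-yn-5-ol; 19 2-{[(4-methoxybenzyl)oxy]methyl}prop-2-enoic acid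
Product: 21 (3R,4R,5S,7R)-3-(tert-butyldimethylsilyloxy)-4-[3-(tert-butyldimethylsilyloxy)prop-1-en-2-yl]-7-methyl-7-(triethylsilyloxy)non-1-en-8-yn-5-yl 2-{[(4-methoxybenzyl)oxy]methyl}prop-2-enoate, via mixed anhydride 20 (not isolated)
Conditions: 2,4,6-trichlorobenzoyl chloride, Et3N, toluene, rt; then 16, DMAP, rt
Reagents that add atoms: none
Why: Yamaguchi esterification through 20 is the standard way to acylate a hindered secondary alcohol with an unsaturated acid. The C8–O bond is not broken, so its configuration is retained.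

Step 14
Reactants: 21 (3R,4R,5S,7R)-3-(tert-butyldimethylsilyloxy)-4-[3-(tert-butyldimethylsilyloxy)prop-1-en-2-yl]-7-methyl-7-(triethylsilyloxy)non-1-en-8-yn-5-yl 2-{[(4-methoxybenzyl)oxy]methyl}prop-2-enoate
Product: 22 (3R,4R,5S,7R)-3-(tert-butyldimethylsilyloxy)-4-[3-(tert-butyldimethylsilyloxy)prop-1-en-2-yl]-7-methyl-8-oxo-7-(triethylsilyloxy)non-1-en-5-yl 2-{[(4-methoxybenzyl)oxy]methyl}prop-2-enoate
Conditions: (IPr)AuCl/AgSbF6 (cat.), 1,4-dioxane/H2O, 50 °C
Reagents that add atoms: water, O
Why: Gold(I)-catalysed Markovnikov hydration of a terminal alkyne gives the methyl ketone under near-neutral conditions. Alkenes, silyl ethers and the ester are not activated, and the silyl ether at C10 disfavours ionisation (Meyer–Schuster pathway).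

Step 15
Reactants: 22 (3R,4R,5S,7R)-3-(tert-butyldimethylsilyloxy)-4-[3-(tert-butyldimethylsilyloxy)prop-1-en-2-yl]-7-methyl-8-oxo-7-(triethylsilyloxy)non-1-en-5-yl 2-{[(4-methoxybenzyl)oxy]methyl}prop-2-enoate
Product: 23 (5R,6R,7S)-5-(tert-butyldimethylsilyloxy)-6-[3-(tert-butyldimethylsilyloxy)prop-1-en-2-yl]-3-{[(4-methoxybenzyl)oxy]methyl}-7-[(2R)-2-methyl-3-oxo-2-(triethylsilyloxy)butyl]-6,7-dihydrooxepin-2(5H)-one
Conditions: Hoveyda–Grubbs II (cat.), toluene (2 mM), 90 °C
Reagents that add atoms: none
Why: Ring-closing metathesis starts at the vinyl group and closes onto the α-substituted acrylate. Seven is the only accessible ring size, since the C11=C13 alkene could give only a cyclobutene or a tetrasubstituted alkene. The small ring forces the Z geometry of C4=C5.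

Step 16
Reactants: 23 (5R,6R,7S)-5-(tert-butyldimethylsilyloxy)-6-[3-(tert-butyldimethylsilyloxy)prop-1-en-2-yl]-3-{[(4-methoxybenzyl)oxy]methyl}-7-[(2R)-2-methyl-3-oxo-2-(triethylsilyloxy)butyl]-6,7-dihydrooxepin-2(5H)-one
Product: 26 (6R,7R,8S,10R)-8-hydroxy furanoheliangolide core (3,10-epoxy-1-oxogermacra-2,4Z,11(13)-triene bearing 6-OTBS 12-OTBS 15-OPMB), via bridged hemiketal adduct 24 (not isolated), via ten-membered diketone 25 (not isolated)
Conditions: LiHMDS (3 equiv), THF (5 mM), −78 → −20 °C; AcOH, −78 °C; then PPTS (cat.), MeOH/CH2Cl2, 0 °C → rt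
Reagents that add atoms: none
Why: Proposed new method: LiHMDS can enolise the ketone of 23 only at C2 (C10 is quaternary), and the C2 enolate adds to the lactone carbonyl C3 in a 7-exo-trig mode (ring C2–C1–C10–C9–C8–O8–C3) to give the bridged adduct 24, whose collapse expels the C8 alkoxide, so that the seven-membered lactone is enlarged by three atoms to the ten-membered carbocycle 25 without any end-to-end macrocyclisation. The closest known reaction types are the Baker–Venkataraman O→C acyl shift of o-acyloxyaryl ketone enolates and the intramolecular nucleophilic acyl substitution of lactones by tethered carbanions with ring enlargement; new here is the ketone-enolate version on an aliphatic ε-lactone that delivers a medium ring. The equilibrium should be pulled forward because 25 is deprotonated at once to a chelated lithium β-diketonate (about ten pKa units below the alkoxide and inert to retro-Claisen attack) and because the strained E-configured lactone ester is lost. In the acidic second stage the triethylsilyl group leaves, O10 adds to C3 (5-exo-trig) and water is lost, which closes the 3(2H)-furanone irreversibly as a vinylogous ester and with it the 11-oxabicyclo[6.2.1] core. No lasting stereocentre is created: C3 in 24 is fixed by the O8 bridge and returns to sp2, Z-C4=C5 is inherited from the seven-membered ring, E-C2=C3 is dictated by the five-membered ring, and C6, C7, C8 and C10 carry no hydrogen that competes with the methyl ketone under kinetic conditions. Chemoselectivity rests on the substrate: C3 is the only acyl electrophile because C12 is held at the alcohol level (no second lactone carbonyl, no Michael acceptor), 1,4-attack at C5 would need an eight-membered transition state at a β-substituted carbon, and lithium at low temperature slows O6→O8 silyl migration and E1cB loss of the C15 ether. The step releases O8 as the only free hydroxyl group, ready for the tiglate.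

Step 17
Reactants: 26 (6R,7R,8S,10R)-8-hydroxy furanoheliangolide core (6-OTBS 12-OTBS 15-OPMB); 27 (E)-2-methylbut-2-enoyl chloride
Product: 28 (6R,7R,8S,10R)-8-tigloyloxy core (6-OTBS 12-OTBS 15-OPMB)
Conditions: 27, Et3N, DMAP, CH2Cl2, 0 °C → rt
Reagents that add atoms: none
Why: DMAP-catalysed acylation of the only free hydroxyl. The E (tiglate) geometry is the thermodynamically stable one, so it cannot be degraded by acylpyridinium isomerisation. The C8–O bond is untouched.

Step 18
Reactants: 28 (6R,7R,8S,10R)-8-tigloyloxy core (6-OTBS 12-OTBS 15-OPMB)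
Product: 29 (6R,7S,8S,10R)-6,12-dihydroxy-8-tigloyloxy core (15-OPMB)
Conditions: HF·pyridine, pyridine, THF, 0 °C → rt
Reagents that add atoms: none
Why: Acidic fluoride removes both silyl ethers. The absence of alkoxide keeps the O8 ester from migrating to O6 and spares the base-sensitive dienone.

Step 19
Reactants: 29 (6R,7S,8S,10R)-6,12-dihydroxy-8-tigloyloxy core (15-OPMB)
Product: 32 15-O-(4-methoxybenzyl)lychnophorolide B, via hydroxy enal 30 (not isolated), via lactol 31 (not isolated)
Conditions: TEMPO (cat.), PhI(OAc)2, CH2Cl2, rt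
Reagents that add atoms: none
Why: Oxoammonium oxidative lactonisation of a 2-methylene-1,4-diol: the primary allylic alcohol is oxidised first to 30, O6–H closes to 31, and the lactol is oxidised to the α-methylene-γ-butyrolactone. O8 is acylated, so only the 6,12-lactone can form. The trans ring fusion follows from C6 and C7.

Step 20
Reactants: 32 15-O-(4-methoxybenzyl)lychnophorolide B
Product: 33 lychnophorolide B
Conditions: DDQ, CH2Cl2/pH 7 buffer, 0 °C
Reagents that add atoms: none
Why: Oxidative cleavage of the 4-methoxybenzyl ether by DDQ is neutral and leaves the electron-poor dienone, the α-methylene lactone and the tiglate untouched. No stereocentre is affected.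

## Compound list

1 | (E)-3-methylpent-2-en-4-yn-1-ol | C#C/C(C)=C/CO | starting material
2 | [(2S,3S)-3-ethynyl-3-methyloxiran-2-yl]methanol | OC[C@@H]1O[C@@]1(C)C#C | intermediate
3 | (3R)-3-methylpent-4-yne-1,3-diol | OCC[C@@](C)(O)C#C | intermediate
4 | (3R)-3-methyl-1,3-bis(triethylsilyloxy)pent-4-yne | CC[Si](CC)(CC)OCC[C@@](C)(O[Si](CC)(CC)CC)C#C | intermediate
5 | (3R)-3-methyl-3-(triethylsilyloxy)pent-4-ynal | O=CC[C@@](C)(O[Si](CC)(CC)CC)C#C | intermediate
6 | (4R)-4-benzyl-1,3-oxazolidin-2-one | O=C1N[C@H](Cc2ccccc2)CO1 | starting material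
7 | 3-methylbut-2-enoyl chloride | CC(C)=CC(=O)Cl | starting material
8 | (4R)-4-benzyl-3-(3-methylbut-2-enoyl)-1,3-oxazolidin-2-one | CC(C)=CC(=O)N1[C@H](Cc2ccccc2)COC1=O | intermediate
9 | (Z)-dibutylboron dienolate of 8 (not isolated) | C=C(C)/C=C(\OB(CCCC)CCCC)N1[C@H](Cc2ccccc2)COC1=O | intermediate
10 | syn-aldol imide, (2R,3S,5R)-acyl chain on the (4R)-auxiliary | O=C([C@H](C(C)=C)[C@@H](O)C[C@@](C)(O[Si](CC)(CC)CC)C#C)N1[C@H](Cc2ccccc2)COC1=O | intermediate
11 | (2R,3S,5R)-Weinreb amide | CON(C)C(=O)[C@H](C(C)=C)[C@@H](O)C[C@@](C)(O[Si](CC)(CC)CC)C#C | intermediate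
12 | (4R,5S,7R)-β-hydroxy vinyl ketone | C=CC(=O)[C@H](C(C)=C)[C@@H](O)C[C@@](C)(O[Si](CC)(CC)CC)C#C | intermediate
13 | O8-diethylboron chelate of 12 (dative O→B bond not drawn; not isolated) | C=CC(=O)[C@H](C(C)=C)[C@@H](OB(CC)CC)C[C@@](C)(O[Si](CC)(CC)CC)C#C | intermediate
14 | (3R,4R,5S,7R)-syn-1,3-diol with isopropenyl group | C=C[C@@H](O)[C@H](C(C)=C)[C@@H](O)C[C@@](C)(O[Si](CC)(CC)CC)C#C | intermediate
15 | (3R,4R,5S,7R)-triol (C12 hydroxylated) | C=C[C@@H](O)[C@H](C(=C)CO)[C@@H](O)C[C@@](C)(O[Si](CC)(CC)CC)C#C | intermediate
16 | 6,12-bis-TBS ether with free O8–H | C=C[C@@H](O[Si](C)(C)C(C)(C)C)[C@H](C(=C)CO[Si](C)(C)C(C)(C)C)[C@@H](O)C[C@@](C)(O[Si](CC)(CC)CC)C#C | intermediate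
17 | 2-(bromomethyl)prop-2-enoic acid | C=C(CBr)C(=O)O | starting material
18 | (4-methoxyphenyl)methanol | COc1ccc(CO)cc1 | starting material
19 | 2-{[(4-methoxybenzyl)oxy]methyl}prop-2-enoic acid | C=C(COCc1ccc(OC)cc1)C(=O)O | intermediate
20 | mixed anhydride of 19 with 2,4,6-trichlorobenzoic acid (not isolated) | C=C(COCc1ccc(OC)cc1)C(=O)OC(=O)c1c(Cl)cc(Cl)cc1Cl | intermediate
21 | O8 acrylate ester, alkyne stage | C=C[C@@H](O[Si](C)(C)C(C)(C)C)[C@H](C(=C)CO[Si](C)(C)C(C)(C)C)[C@@H](OC(=O)C(=C)COCc1ccc(OC)cc1)C[C@@](C)(O[Si](CC)(CC)CC)C#C | intermediate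
22 | O8 acrylate ester, methyl ketone stage | C=C[C@@H](O[Si](C)(C)C(C)(C)C)[C@H](C(=C)CO[Si](C)(C)C(C)(C)C)[C@@H](OC(=O)C(=C)COCc1ccc(OC)cc1)C[C@@](C)(O[Si](CC)(CC)CC)C(C)=O | intermediate
23 | seven-membered O8–C3 lactone (5R,6R,7S; side chain 2R) | O=C1O[C@@H](C[C@@](C)(O[Si](CC)(CC)CC)C(C)=O)[C@@H](C(=C)CO[Si](C)(C)C(C)(C)C)[C@H](O[Si](C)(C)C(C)(C)C)C=C1COCc2ccc(OC)cc2 | intermediate
24 | bridged tetrahedral adduct, 11-oxabicyclo[4.4.1]undecene hemiketal, drawn neutral (not isolated) | O[C@]12CC(=O)[C@](C)(O[Si](CC)(CC)CC)C[C@H](O1)[C@@H](C(=C)CO[Si](C)(C)C(C)(C)C)[C@H](O[Si](C)(C)C(C)(C)C)C=C2COCc3ccc(OC)cc3 | intermediate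
25 | ten-membered (4Z)-1,3-diketone with free O8–H, drawn neutral (not isolated) | O=C1CC(=O)/C(COCc2ccc(OC)cc2)=C\[C@@H](O[Si](C)(C)C(C)(C)C)[C@H](C(=C)CO[Si](C)(C)C(C)(C)C)[C@@H](O)C[C@@]1(C)O[Si](CC)(CC)CC | intermediate
26 | 8-hydroxy furanoheliangolide core (6-OTBS, 12-OTBS, 15-OPMB; 6R,7R,8S,10R) | CC(C)(C)[Si](C)(C)O[C@@H]1/C=C(/COCc3ccc(OC)cc3)C2=CC(=O)[C@@](C)(C[C@H](O)[C@H]1C(=C)CO[Si](C)(C)C(C)(C)C)O2 | intermediate
27 | (E)-2-methylbut-2-enoyl chloride (tigloyl chloride) | C/C=C(\C)C(=O)Cl | starting material
28 | 8-tiglate of 26 | CC(C)(C)[Si](C)(C)O[C@@H]1/C=C(/COCc3ccc(OC)cc3)C2=CC(=O)[C@@](C)(C[C@H](OC(=O)/C(C)=C/C)[C@H]1C(=C)CO[Si](C)(C)C(C)(C)C)O2 | intermediate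
29 | 6,12-diol 8-tiglate (15-OPMB) | O[C@@H]1/C=C(/COCc3ccc(OC)cc3)C2=CC(=O)[C@@](C)(C[C@H](OC(=O)/C(C)=C/C)[C@H]1C(=C)CO)O2 | intermediate
30 | 6-hydroxy 12-enal (not isolated) | O[C@@H]1/C=C(/COCc3ccc(OC)cc3)C2=CC(=O)[C@@](C)(C[C@H](OC(=O)/C(C)=C/C)[C@H]1C(=C)C=O)O2 | intermediate
31 | 6,12-lactol, both C12 anomers (not isolated) | C=C1C(O)O[C@@H]2/C=C(/COCc4ccc(OC)cc4)C3=CC(=O)[C@@](C)(C[C@H](OC(=O)/C(C)=C/C)[C@@H]12)O3 | intermediate
32 | 15-O-(4-methoxybenzyl)lychnophorolide B | C=C1C(=O)O[C@@H]2/C=C(/COCc4ccc(OC)cc4)C3=CC(=O)[C@@](C)(C[C@H](OC(=O)/C(C)=C/C)[C@@H]12)O3 | intermediate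
33 | lychnophorolide B | C=C1C(=O)O[C@@H]2/C=C(/CO)C3=CC(=O)[C@@](C)(C[C@H](OC(=O)/C(C)=C/C)[C@@H]12)O3 | target

## Step count and least certain steps

Total step count: 20. Longest linear sequence: 18 steps (steps 1–4, 6–11 and 13–20).

**Step 16 (key step, bears the label "Proposed new method:").**
The acyl shift may fail to go forward, or may revert by attack of the C8 alkoxide on C3 before the diketone is deprotonated, because the ten-membered ring is strained. Three other processes could compete:
- γ-deprotonation at C6 followed by loss of the C15 alkoxide;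
- migration of a silyl group from O6 to the new O8 alkoxide;
- closure of the enol ether through O8 instead of O10 in the acid stage.

The fallback uses only known reaction types, sets out from 16 and 19 and returns at 26. Compound 19 is coupled with N,O-dimethylhydroxylamine (EDC) to the Weinreb acrylamide F1. Compound 16 is deprotonated twice with n-BuLi and acylated at the acetylide carbon by F1 to give the silylated ynone F2. PPTS in methanol frees the tertiary alcohol to give the γ-hydroxy ynone F3. Cationic gold(I) isomerises F3 to the open-chain 3(2H)-furanone F4 (the classical hydroxy-ynone route to furanones). Ring-closing metathesis of F4 at high dilution closes C4=C5 and gives 26. This gives up the ring-expansion advantage and puts the strain on the metathesis, as discussed under Alternative 2.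

**Step 11.**
Site selectivity may be poor, with silylation of O8–H in competition with O6–H, because both are secondary carbinols next to C7.

The fallback sets out from 15 and returns at 22. Silver(I) or gold(I) catalysis induces 5-exo-dig addition of O8–H, the only hydroxyl within reach, to the alkyne and gives the 2-methylenetetrahydrofuran diol F5. This masks O8 and at the same time brings C1 to the ketone level. Exhaustive silylation with TBSCl gives the bis-silyl enol ether F6. Mild aqueous acid (oxalic acid on silica) hydrolyses the enol ether to the hydroxy ketone F7. Yamaguchi esterification of F7 with 19 gives 22, so step 14 is no longer needed.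

**Step 2.**
Hydroalumination of the alkyne next to the newly formed alkoxide, or SN2′ hydride attack on the propargylic epoxide, may compete with the directed opening.

The fallback sets out from 2 and returns at 4. The primary alcohol is silylated (TESCl, imidazole) to the epoxy silyl ether F8. Lithium triethylborohydride, which does not add to alkynes, opens the epoxide by undirected SN2 attack at the less substituted carbon to give the tertiary alcohol F9. TESOTf then gives 4.

**Step 19.**
Oxidation of the secondary allylic C6 carbinol may compete, or lactol closure may be slow in the rigid ring, which would strand the material at the aldehyde level.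

The fallback sets out from 28 and returns at 32. Brief treatment with buffered HF·pyridine removes only the primary silyl ether to give the 12-alcohol F10. Dess–Martin oxidation gives the enal F11 and Pinnick oxidation the acrylic acid F12, with O6 still silylated throughout. HF·pyridine then frees O6–H and the hydroxy acid lactonises (EDC if needed) to 32.

## Further compounds

F1 | step 16 | N-methoxy-N-methyl-2-{[(4-methoxybenzyl)oxy]methyl}prop-2-enamide | C=C(COCc1ccc(OC)cc1)C(=O)N(C)OC
F2 | step 16 | ynone from 16 and F1 (10-OTES, free O8–H) | C=C[C@@H](O[Si](C)(C)C(C)(C)C)[C@H](C(=C)CO[Si](C)(C)C(C)(C)C)[C@@H](O)C[C@@](C)(O[Si](CC)(CC)CC)C#CC(=O)C(=C)COCc1ccc(OC)cc1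
F3 | step 16 | γ-hydroxy ynone (free O10–H and O8–H) | C=C[C@@H](O[Si](C)(C)C(C)(C)C)[C@H](C(=C)CO[Si](C)(C)C(C)(C)C)[C@@H](O)C[C@@](C)(O)C#CC(=O)C(=C)COCc1ccc(OC)cc1
F4 | step 16 | open-chain 3(2H)-furanone triene with free O8–H | C=C[C@@H](O[Si](C)(C)C(C)(C)C)[C@H](C(=C)CO[Si](C)(C)C(C)(C)C)[C@@H](O)C[C@@]1(C)OC(C(=C)COCc2ccc(OC)cc2)=CC1=O
F5 | step 11 | 2-methylenetetrahydrofuran (O8–C1 enol ether) 6,12-diol | C=C[C@@H](O)[C@H](C(=C)CO)[C@@H]1C[C@@](C)(O[Si](CC)(CC)CC)C(=C)O1
F6 | step 11 | 6,12-bis-TBS ether of F5 | C=C[C@@H](O[Si](C)(C)C(C)(C)C)[C@H](C(=C)CO[Si](C)(C)C(C)(C)C)[C@@H]1C[C@@](C)(O[Si](CC)(CC)CC)C(=C)O1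
F7 | step 11 | 8-hydroxy methyl ketone (open form), 6,12-bis-TBS, 10-TES | C=C[C@@H](O[Si](C)(C)C(C)(C)C)[C@H](C(=C)CO[Si](C)(C)C(C)(C)C)[C@@H](O)C[C@@](C)(O[Si](CC)(CC)CC)C(C)=O
F8 | step 2 | triethylsilyl ether of 2 | CC[Si](CC)(CC)OC[C@@H]1O[C@@]1(C)C#C
F9 | step 2 | (3R)-3-methyl-1-(triethylsilyloxy)pent-4-yn-3-ol | CC[Si](CC)(CC)OCC[C@@](C)(O)C#C
F10 | step 19 | 12-alcohol, 6-OTBS, 8-tiglate, 15-OPMB | CC(C)(C)[Si](C)(C)O[C@@H]1/C=C(/COCc3ccc(OC)cc3)C2=CC(=O)[C@@](C)(C[C@H](OC(=O)/C(C)=C/C)[C@H]1C(=C)CO)O2
F11 | step 19 | 12-enal, 6-OTBS, 8-tiglate, 15-OPMB | CC(C)(C)[Si](C)(C)O[C@@H]1/C=C(/COCc3ccc(OC)cc3)C2=CC(=O)[C@@](C)(C[C@H](OC(=O)/C(C)=C/C)[C@H]1C(=C)C=O)O2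
F12 | step 19 | 12-acrylic acid, 6-OTBS, 8-tiglate, 15-OPMB | CC(C)(C)[Si](C)(C)O[C@@H]1/C=C(/COCc3ccc(OC)cc3)C2=CC(=O)[C@@](C)(C[C@H](OC(=O)/C(C)=C/C)[C@H]1C(=C)C(=O)O)O2
A1 | alternative 1 | seco (Z)-enal with (Z)-2-(bromomethyl)enoate terminus (8-tiglate, 15-OTBS) | O=C/C=C(/CO[Si](C)(C)C(C)(C)C)C1=CC(=O)[C@@](C)(C[C@H](OC(=O)/C(C)=C/C)/C=C(\CBr)C(=O)OC)O1
A2 | alternative 2 | open triene with finished lactone, tiglate and furanone (15-OTBS) | C=C[C@H]1OC(=O)C(=C)[C@@H]1[C@@H](OC(=O)/C(C)=C/C)C[C@@]2(C)OC(C(=C)CO[Si](C)(C)C(C)(C)C)=CC2=O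
A3 | alternative 3 | α-methyl diazoketone on a 2,6-cis 6-vinyl-3,6-dihydro-2H-pyran | CC(=[N+]=[N-])C(=O)C[C@H]1O[C@@H](C=C)[C@H](O[Si](C)(C)C(C)(C)C)C=C1CO[Si](C)(C)C(C)(C)C
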